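**Retrosynthetic overview**
1. The route rests on the monocycle: a cyclohexane made of the ring carbon C(=CH2), the adjacent (S)-CH that carries the chain, the adjacent CMe2 and three CH2. This is the singly cyclised end of an (E,E)-farnesyl-type chain, so the CMe2–CH ring bond is cut last, giving a decalin-tailed tetraene for closure by a squalene–hopene cyclase variant.
2. The tetraene is cut at the sp3–sp2 bond between the second CH2 of the decalin side chain and the neighbouring trisubstituted alkene (Negishi coupling of a homoallylic zinc iodide with an (E)-alkenyl iodide).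
3. The decalin half comes from (+)-sclareolide, which supplies rings A and B and both ring-fusion centres C5 and C10 (drimane numbering); the tetrasubstituted C8=C9 alkene is made by acid-mediated lactone opening and elimination. The alkenyl iodide comes from (E)-geranylacetone via the terminal alkyne and Zr-catalysed carboalumination–iodination.
4. Ring order: rings A and B are bought with sclareolide; the monocycle is formed last, in the enzymatic step.

Key step: step 7

Assumption: geranylacetone is bought as the isomerically enriched (E)-isomer, and the cyclase variant is a catalyst obtained by standard expression in Escherichia coli, not a starting material.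

**Route**

Step 1
Reactants: 1 (+)-sclareolide
Product: 3 methyl 2-[(4aS,8aS)-2,5,5,8a-tetramethyl-3,4,4a,5,6,7,8,8a-octahydronaphthalen-1-yl]acetate, via unsaturated acid 2 (not isolated)
Conditions: conc. H2SO4, MeOH, 65 °C, prolonged heating; chromatography on AgNO3-impregnated SiO2
Reagents that add atoms: methanol, CO
Why: Acid-catalysed alkyl–oxygen cleavage of the tertiary lactone C8–O bond, E1 loss of H-9 under thermodynamic control towards the tetrasubstituted C8=C9 alkene and Fischer esterification of the freed acid in methanol should give 3, the ring-fusion centres C5 and C10 taking no part and minor trisubstituted and exocyclic alkene isomers being removed on AgNO3–silica.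

Step 2
Reactants: 3 methyl ester
Product: 4 2-[(4aS,8aS)-2,5,5,8a-tetramethyl-3,4,4a,5,6,7,8,8a-octahydronaphthalen-1-yl]ethan-1-ol
Conditions: LiAlH4, THF, 0 °C to rt; aqueous work-up
Reagents that add atoms: none
Why: LiAlH4 reduction of an ester to the primary alcohol, to which the isolated tetrasubstituted alkene is inert.

Step 3
Reactants: 4 homoallylic alcohol
Product: 5 (4aS,8aS)-1-(2-iodoethyl)-2,5,5,8a-tetramethyl-3,4,4a,5,6,7,8,8a-octahydronaphthalene
Conditions: PPh3, imidazole, I2 (premixed), CH2Cl2, 0 °C to rt, dark
Reagents that add atoms: iodine, II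
Why: Appel-type iodination of an unhindered primary alcohol by SN2 displacement of the alkoxyphosphonium ion with iodide, under imidazole-buffered conditions in which premixing leaves little free iodine to touch the alkene.

Step 4
Reactants: 6 (E)-geranylacetone
Product: 8 (5E)-6,10-dimethylundeca-5,9-dien-1-yne, via enol phosphate 7 (not isolated)
Conditions: LiN(i-Pr)2 (LDA, 1.1 equiv), THF, −78 °C; ClP(O)(OEt)2, −78 °C to rt; LDA (2.3 equiv), −78 °C to rt; then H2O
Reagents that add atoms: none
Why: Methyl ketone to terminal alkyne conversion by kinetic enolisation at the methyl group, O-phosphorylation and LDA-induced E2 elimination of diethyl phosphate, the excess base holding the product as its acetylide so that no allene or internal alkyne forms while the trisubstituted alkenes stay untouched.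

Step 5
Reactants: 8 dienyne
Product: 10 (1E,5E)-1-iodo-2,6,10-trimethylundeca-1,5,9-triene, via alkenylalane 9 (not isolated)
Conditions: Me3Al (2 equiv), Cp2ZrCl2 (0.25 equiv), CH2Cl2, rt; then I2, THF, −30 to 0 °C
Reagents that add atoms: trimethylaluminium, C[Al](C)C; iodine, II
Why: Zirconium-catalysed carboalumination adds methyl and aluminium syn across the terminal alkyne with aluminium at the terminal carbon, and iodinolysis of the alkenyl–aluminium bond with retention should give the (E)-iodide, trisubstituted alkenes being unreactive.

Step 6
Reactants: 5 homoallylic iodide; 10 (E)-alkenyl iodide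
Product: 12 (4aS,8aS)-2,5,5,8a-tetramethyl-1-[(3E,7E)-4,8,12-trimethyltrideca-3,7,11-trien-1-yl]-3,4,4a,5,6,7,8,8a-octahydronaphthalene (bicyclic tetraene), via alkylzinc iodide 11 (not isolated)
Conditions: 5 (1.25 equiv), Zn dust (activated with 5 mol% BrCH2CH2Br and 1 mol% Me3SiCl), LiCl, THF, 40 °C; then 10, Pd(PPh3)4 (5 mol%), THF, rt to 40 °C
Reagents that add atoms: none
Why: Negishi cross-coupling, in which zerovalent palladium inserts into the alkenyl C–I bond with retention, the primary homoallylic zinc iodide transmetalates and reductive elimination forms the sp3–sp2 bond with the E geometry kept, all without any acid that could move the tetrasubstituted alkene.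

Step 7
Reactants: 12 bicyclic tetraene
Product: 13 (4aS,8aS)-1-{(3E)-6-[(1S)-2,2-dimethyl-6-methylidenecyclohexyl]-4-methylhex-3-en-1-yl}-2,5,5,8a-tetramethyl-3,4,4a,5,6,7,8,8a-octahydronaphthalene (target)
Conditions: Alicyclobacillus acidocaldarius squalene–hopene cyclase, Asp377Cys variant (cell-free extract of recombinant Escherichia coli), 12 dispersed with Triton X-100 (0.2% w/v), citric acid/trisodium citrate buffer pH 6.0, 50–60 °C, 24–48 h; hexane extraction; chromatography on AgNO3-impregnated SiO2 with recycling of unreacted 12
Reagents that add atoms: none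
Why: The cyclase should bind the all-E isoprenoid end of 12 in a chair fold at the bottom of its hydrophobic cavity, where the aspartic acid of the DXDD motif (Asp376) protonates the terminal Me2C=CH alkene at CH; the tertiary cation is captured by the next trisubstituted alkene to form the CMe2–CH bond, and the new tertiary ring cation loses a methyl proton to give the exocyclic methylene. The closest known reaction is the arrest of squalene after its first ring by this same variant, which gives the monocyclic hydrocarbon 3-deoxyachilleol A; 12 is that substrate with its far end already cyclised, so productive binding of the decalin tail is the open point. The ring closes in a 6-endo-trig cation–olefin mode through a chair transition state. The new (S) centre at the ring CH is set by the enzyme alone, whose fold presents one face of the attacking alkene to the cation (the face selection that gives the (S)-monocycle from squalene), the decalin stereocentres lying eight or more bonds away. The step needs site selectivity for the terminal alkene, arrest after one ring and methyl rather than ring-CH2 deprotonation; the first should follow because only the slim isopropylidene end can reach the buried acid, the others are properties of the variant's active site, and the near-neutral buffer contains no free acid that could isomerise the exocyclic or the tetrasubstituted alkene.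

**Compound list**
1 | (+)-sclareolide, (3aR,5aS,9aS,9bR)-3a,6,6,9a-tetramethyldecahydronaphtho[2,1-b]furan-2(1H)-one | C[C@]12CCCC([C@@H]1CC[C@@]3([C@@H]2CC(=O)O3)C)(C)C | starting material
2 | 2-[(4aS,8aS)-2,5,5,8a-tetramethyl-3,4,4a,5,6,7,8,8a-octahydronaphthalen-1-yl]acetic acid | OC(=O)CC1=C(C)CC[C@H]2C(C)(C)CCC[C@]12C | intermediate
3 | methyl 2-[(4aS,8aS)-2,5,5,8a-tetramethyl-3,4,4a,5,6,7,8,8a-octahydronaphthalen-1-yl]acetate | COC(=O)CC1=C(C)CC[C@H]2C(C)(C)CCC[C@]12C | intermediate
4 | 2-[(4aS,8aS)-2,5,5,8a-tetramethyl-3,4,4a,5,6,7,8,8a-octahydronaphthalen-1-yl]ethan-1-ol | OCCC1=C(C)CC[C@H]2C(C)(C)CCC[C@]12C | intermediate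
5 | (4aS,8aS)-1-(2-iodoethyl)-2,5,5,8a-tetramethyl-3,4,4a,5,6,7,8,8a-octahydronaphthalene | ICCC1=C(C)CC[C@H]2C(C)(C)CCC[C@]12C | intermediate
6 | (E)-geranylacetone, (5E)-6,10-dimethylundeca-5,9-dien-2-one | CC(C)=CCC/C(C)=C/CCC(C)=O | starting material
7 | diethyl (5E)-6,10-dimethylundeca-1,5,9-trien-2-yl phosphate | CC(C)=CCC/C(C)=C/CCC(=C)OP(=O)(OCC)OCC | intermediate
8 | (5E)-6,10-dimethylundeca-5,9-dien-1-yne | CC(C)=CCC/C(C)=C/CCC#C | intermediate
9 | dimethyl[(1E,5E)-2,6,10-trimethylundeca-1,5,9-trien-1-yl]alumane | CC(C)=CCC/C(C)=C/CC/C(C)=C/[Al](C)C | intermediate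
10 | (1E,5E)-1-iodo-2,6,10-trimethylundeca-1,5,9-triene | CC(C)=CCC/C(C)=C/CC/C(C)=C/I | intermediate
11 | {2-[(4aS,8aS)-2,5,5,8a-tetramethyl-3,4,4a,5,6,7,8,8a-octahydronaphthalen-1-yl]ethyl}zinc iodide | I[Zn]CCC1=C(C)CC[C@H]2C(C)(C)CCC[C@]12C | intermediate
12 | (4aS,8aS)-2,5,5,8a-tetramethyl-1-[(3E,7E)-4,8,12-trimethyltrideca-3,7,11-trien-1-yl]-3,4,4a,5,6,7,8,8a-octahydronaphthalene | CC(C)=CCC/C(C)=C/CC/C(C)=C/CCC1=C(C)CC[C@H]2C(C)(C)CCC[C@]12C | intermediate
13 | (4aS,8aS)-1-{(3E)-6-[(1S)-2,2-dimethyl-6-methylidenecyclohexyl]-4-methylhex-3-en-1-yl}-2,5,5,8a-tetramethyl-3,4,4a,5,6,7,8,8a-octahydronaphthalene | C=C1CCCC(C)(C)[C@@H]1CC/C(C)=C/CCC1=C(C)CC[C@H]2C(C)(C)CCC[C@]12C | target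

**Step count**
Total: 7 steps. Longest linear sequence: 5 steps (steps 1, 2, 3, 6, 7 from sclareolide); the geranylacetone branch has 4 (steps 4, 5, 6, 7).

**Steps most likely to fail**

Step 7. The variant may not bind the decalin-tailed substrate productively, giving no turnover, or it may quench the ring cation by ring-CH2 deprotonation or by water. The fallback drops the enzymatic closure and brings in the monocycle with its stereocentre already fixed. It sets out from alkylzinc iodide 11 (made from 5 as in step 6) and comes back at target 13. The ketone 4-[(1S)-2,2-dimethyl-6-methylidenecyclohexyl]butan-2-one F1 ((S)-γ-dihydroionone) is a known ambergris ketone, obtainable enantioenriched by the established lipase-resolution chemistry of the γ-ionone series followed by conjugate reduction. It would be taken through the same operations as geranylacetone: LDA and ClP(O)(OEt)2 to the enol phosphate F2, LDA elimination to the alkyne F3, Me3Al/Cp2ZrCl2 carboalumination to the alkenylalane F4 and iodinolysis to the (E)-alkenyl iodide F5. Pd(PPh3)4-catalysed Negishi coupling of F5 with 11 would then give 13 directly. The 1,1-disubstituted exocyclic alkene is expected to be inert to carboalumination.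

Step 1. Regiocontrol in the cationic elimination may be incomplete, with the trisubstituted and exocyclic alkene isomers persisting, or the C8 cation may rearrange by hydride and methyl shifts. The fallback fixes the alkene position by a reductive, non-cationic lactone opening; it sets out from 1 and comes back at 4 by way of acid 2. Enolisation of 1 with LDA and trapping with PhSeBr on the less hindered face should give 11-(phenylselanyl)sclareolide F6, with selenium cis to H-9. H2O2 oxidation and selenoxide syn-elimination, for which H-9 is the only β-hydrogen, would give the butenolide 9(11)-didehydrosclareolide F7. SmI2 (THF–HMPA, t-BuOH) should then cleave the γ C8–O bond of the unsaturated lactone, and kinetic α-protonation of the resulting dienolate places the alkene at C8=C9, giving acid 2. LiAlH4 reduces 2 to alcohol 4.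

Step 6. Zinc insertion may be sluggish, the alkylzinc may be protonated, or the coupling may be eroded by homocoupling of the alkenyl iodide and β-hydride elimination at alkylpalladium. The fallback is a B-alkyl Suzuki–Miyaura coupling through a boron ate complex; it sets out from 5 and comes back at 12. Iodide 5 is exchanged with t-BuLi (2 equiv, Et2O, −78 °C) to the alkyllithium F8, which is trapped with B-methoxy-9-BBN to the lithium borate F9. F9 is coupled in the same flask with 10 using PdCl2(dppf), K3PO4, DMF–THF at rt.

**Further compounds**
F1 | step 7 | 4-[(1S)-2,2-dimethyl-6-methylidenecyclohexyl]butan-2-one, (S)-γ-dihydroionone | C=C1CCCC(C)(C)[C@@H]1CCC(C)=O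
F2 | step 7 | diethyl 4-[(1S)-2,2-dimethyl-6-methylidenecyclohexyl]but-1-en-2-yl phosphate | C=C1CCCC(C)(C)[C@@H]1CCC(=C)OP(=O)(OCC)OCC
F3 | step 7 | (1S)-1-(but-3-yn-1-yl)-2,2-dimethyl-6-methylidenecyclohexane | C=C1CCCC(C)(C)[C@@H]1CCC#C
F4 | step 7 | {(1E)-4-[(1S)-2,2-dimethyl-6-methylidenecyclohexyl]-2-methylbut-1-en-1-yl}dimethylalumane | C=C1CCCC(C)(C)[C@@H]1CC/C(C)=C/[Al](C)C
F5 | step 7 | (1S)-1-[(3E)-4-iodo-3-methylbut-3-en-1-yl]-2,2-dimethyl-6-methylidenecyclohexane | C=C1CCCC(C)(C)[C@@H]1CC/C(C)=C/I
F6 | step 1 | 11-(phenylselanyl)sclareolide, selenium cis to H-9 | C[C@]12CCCC([C@@H]1CC[C@@]3([C@@H]2[C@H]([Se]c4ccccc4)C(=O)O3)C)(C)C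
F7 | step 1 | 9(11)-didehydrosclareolide, butenolide with the C9=C11 alkene conjugated to the lactone carbonyl | C[C@]12CCCC([C@@H]1CC[C@@]3(C2=CC(=O)O3)C)(C)C
F8 | step 6 | {2-[(4aS,8aS)-2,5,5,8a-tetramethyl-3,4,4a,5,6,7,8,8a-octahydronaphthalen-1-yl]ethyl}lithium | [Li]CCC1=C(C)CC[C@H]2C(C)(C)CCC[C@]12C
F9 | step 6 | lithium 9-methoxy-9-{2-[(4aS,8aS)-2,5,5,8a-tetramethyl-3,4,4a,5,6,7,8,8a-octahydronaphthalen-1-yl]ethyl}-9-borabicyclo[3.3.1]nonan-9-uide | [Li+].CO[B-]1(CCC3=C(C)CC[C@H]4C(C)(C)CCC[C@]34C)C2CCCC1CCC2
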